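A small charge of free catalyst, 2.5 mol% on substrate in beta, shares the flask with an impurity, and the earlier runs suggest that the impurity takes a fixed toll of that charge.

| setting | beta | alpha | eta | gamma | dusk | midnight | dawn | autumn |
|---|---|---|---|---|---|---|---|---|
| substrate | 0.19 M | 0.13 M | 0.29 M | 0.19 M | 0.19 M (fed, over 4.80 min) | 0.19 M | 0.19 M | 0.19 M |
| free catalyst | 2.5 mol% | 2.5 mol% | 2.5 mol% | 3.8 mol% | 2.5 mol% | 2.5 mol% | 2.5 mol% | 2.5 mol% |
| impurity | 2.9 mM | 2.9 mM | 2.9 mM | 2.9 mM | 2.9 mM | 2.9 mM | 2.9 mM | 2.9 mM |
| remark | run made earlier | run made earlier | run made earlier | run made earlier | a stirred flask in which substrate is dosed at a steady rate over 4.80 min without added volume, worked up at 6.0 min | a closed flask charged with all of it at once and left for 6.0 min | one stirred flow tank at steady state, fed with the mixture as stated, mean residence time 30.0 min | a single well-mixed tank run continuously and read at steady state, 6.0 min in it on average |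
| time |  |  |  |  | 6.0 min | 6.0 min |  |  |

- beta (time / min: product / %, substrate / %): 0.500: 0, 101; 0.833: 3, 97; 1.33: 4, 97; 2.00: 4, 94; 4.00: 10, 90; 6.00: 13, 86
- alpha (time / min: product / %, substrate / %): 0.417: 0, 98; 0.667: 3, 100; 1.00: 0, 101; 2.00: 0, 102; 3.00: 4, 101; 5.00: 4, 99
- eta (time / min: product / %, substrate / %): 0.333: 2, 96; 1.00: 3, 93; 1.50: 8, 94; 2.50: 9, 90; 4.00: 16, 84; 5.00: 21, 78
- gamma (time / min: product / %, substrate / %): 1.00: 6, 95; 2.00: 8, 90; 3.00: 17, 82; 4.00: 24, 73; 5.00: 27, 70

(readings scatter by 1.5 percentage points)

- the stated concentrations are those of everything mixed, before any reaction; amounts are the same in each set-up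
- what was read earlier has a scatter of 1.5 percentage points, one standard deviation
- the feed brings no volume worth counting
- the earlier runs were made in a closed, stirred flask

- the set-up with the highest amount of product at the outlet or at the end, in percent of the substrate put in ("none" if the first two lie within 2 percentage points) (dusk / midnight / dawn / autumn / none)
- amount of product at the outlet or at the end, in percent of the substrate put in, dusk
- amount of product at the outlet or at the end, in percent of the substrate put in, midnight
- amount of product at the outlet or at the end, in percent of the substrate put in, dawn
- amount of product at the outlet or at the end, in percent of the substrate put in, autumn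

1. The first instants. This reckoning supposes that the impurity takes catalyst one for one. In beta the catalyst charge of 4.75 mM stands above the 2.9 mM of impurity, so the impurity is the limiting reagent of this loss. The live share, the fraction of the catalyst charge left once each impurity has taken one catalyst, is 38.9% in beta. The alpha run has the same impurity against a smaller charge, so its live share is 10.8%, and it reads 4% product at 5.00 min, while beta reads 13% at 6.00 min.

2. The middle. The beta curve stays near straight. Product per live catalyst reads 2.23 min⁻¹ in beta and 2.38 min⁻¹ in gamma, at a different loading. Both are readings, with their scatter.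

3. The end. Midnight repeats beta, and autumn should lie near it. Dusk has the same live share but receives its substrate over 4.80 min, so this reckoning puts it somewhat lower. Dawn has a mean residence time of 30.0 min, and the beta pace carried that far gives 65.0%, above the beta reading. The beta pace was read with 86% or more of the substrate standing, and this reckoning leaves open how far the pace falls in a tank holding 35.0%.

The forecast names dawn, with 12% for dusk, 13.5% for midnight, 63% for dawn and 13% for autumn, the impurity being “assumed to bind catalyst tightly”.

The flasks give 10.5% in dusk, 14.3% in midnight, 54.5% in dawn and 14.1% in autumn, so dawn leads, standing 8.5 percentage points under the forecast with 45.0% of the substrate at its outlet.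

    free catalyst + impurity → spent catalyst (k = 18800 L mol⁻¹ min⁻¹)
    substrate + free catalyst → catalyst intermediate (k = 46.4 L mol⁻¹ min⁻¹)
    catalyst intermediate → free catalyst + product (k = 3.53 min⁻¹)

In dusk at 3.00 min, with the feed still running, spent catalyst stands at 61.1% of the catalyst charged, against 61.1% reckoned as the complement of the live share. The same flask at 4.2 mol% has a live share of 63.7%, which gives 2.75 times the live catalyst of dusk per substrate, and at 6.0 min it holds 27.2% product, 2.59 times the 10.5% of dusk.

The readings were generated by integration for substances that don't exist; scatter was added.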